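The numbers in the tables are simulated from invented constants; the scatter is artificial.

Leave the scavenger alone. The south-west and south runs, at 0.48 M and 1.7 M of it, read 45.7 % and 45.1 % of solid substrate after 4.00 min, a gap of 0.6 percentage points with a scatter of 0.5 points per reading.

in all of them: solid substrate 0.56 M; partner 1.68 M
- south-west: scavenger 0.48 M; run made earlier
- south: scavenger 1.7 M; run made earlier
- Sunday's: scavenger 0.670 M; time 8.0 min
- Monday's: scavenger 1.30 M; time 8.0 min
- Thursday's: scavenger 2.70 M; time 8.0 min

| run | time / min | solid substrate / % | mono adduct / % |
|---|---|---|---|
| south-west | 0.667 | 87.5 | 7.5 |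
| south-west | 1.33 | 78.8 | 15.7 |
| south-west | 2.00 | 69.5 | 23.9 |
| south-west | 2.50 | 64.1 | 29.0 |
| south-west | 3.00 | 57.6 | 35.4 |
| south-west | 4.00 | 45.7 | 45.1 |
| south | 0.333 | 91.5 | 3.0 |
| south | 0.500 | 89.0 | 5.4 |
| south | 0.833 | 84.2 | 10.6 |
| south | 1.33 | 78.9 | 15.9 |
| south | 2.50 | 64.3 | 30.2 |
| south | 4.00 | 45.1 | 45.3 |

(standard deviation of a reading: 0.5 percentage points)

1. part of the solid substrate that has reacted (what has only dissolved counts as not reacted) at the end, Sunday's
2. part of the solid substrate that has reacted (what has only dissolved counts as not reacted) at the end, Monday's
3. part of the solid substrate that has reacted (what has only dissolved counts as not reacted) at the end, Thursday's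
4. what raising the concentration of scavenger from its lowest to its highest value here does to the part of the solid substrate that has reacted (what has only dissolved counts as not reacted) (changes below 5 percentage points count as none) (it falls / no change / it rises)

- solid substrate is a solid; its amount is given per volume of the solution
- at the start none of the solid substrate is in solution
- what has only dissolved of solid substrate counts as not reacted

The flask holds solid, a dissolved part and mono adduct. At the first south reading, solid and mono adduct leave 5.50 % unaccounted for. I take that as the dissolved part and hold it steady, so the mean of those two solid readings puts the reacted part after 4.00 min at 49.1 %.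

With a steady dissolved level I take the rate as proportional to [partner], pseudo-first-order in partner, one partner used per substrate reacted. Free partner then shrinks by exp(−λt), and the amount reacted is the charged [partner] minus what is left. The readings give λ = 0.0447 min⁻¹, the share of free partner used per minute.

When you come at 8.0 min, expect 0.505 M reacted, which is 90.2 % of the charge, with 4.30 % still solid. I write that same number for Sunday's, Monday's and Thursday's, hence no change, though Thursday's lies beyond the runs.

The forecast gives 95 %, 95 % and 95 % with no change, reading that “the substrate falls in a straight line”, and its figure for Sunday's is higher than mine.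

The flasks give 91.5 %, 91.6 % and 91.7 %: no change.

    partner + mono adduct → double product + released group (k = 5.00 × 10⁻⁴ L mol⁻¹ s⁻¹)
    solid substrate ⇌ starting material, rate k2*(cs2 - [starting material]) while solid is left; crystals form when [starting material] > cs2 (solubility = 38.0 mM, k = 0.140 s⁻¹)
    partner + released group ⇌ idle adduct, settled at all times (K = 0.730 L mol⁻¹)
    starting material + partner → mono adduct + released group (k = 0.0260 L mol⁻¹ s⁻¹)
    mono adduct + released group → side product (k = 0.00340 L mol⁻¹ s⁻¹)
    scavenger + released group → scavenged by-product (k = 1.10 L mol⁻¹ s⁻¹)

In Sunday's flask, starting material stood at 5.40 % at 4.00 min and 5.64 % at 8.00 min, while solid substrate fell from 45.4 % to 2.84 % and partner from 82.1 % to 64.7 %. Scavenger took up the released group throughout, with a half-life of 0.10 min at the end. My 0.0447 min⁻¹ put Sunday's at 90.2 % against 91.5 %. For the flask like Sunday's but with 0.95 M of solid substrate, the same 0.505 M gives 53.2 %, and that flask, with 42.7 % still solid, stands at 53.9 %.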